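Ring A is cut across C1–C2 and C5–C6 into an alkyne (C1, C6) that already carries the C1 carboxyl and the ring B oxygen, and a 1,1-dimethoxy-3-silyloxybutadiene (C2–C5). The step exploits the meta relation of the C3 oxygen and the C1 carboxyl in ring A: a cleavable silicon bridge between them makes the [4+2] addition intramolecular and forces OMe-bearing C5 onto the aryloxy carbon C6; methanol loss then delivers the arene with the hindered diaryl ether in place. The precursor is the ring B 3-aryloxypropiolate, silyl-esterified by the dienol chlorosilane. Acylation of a ring C–ring D phenol and hydrogenolysis of three benzyl ethers finish the synthesis.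

Key step: step 7

Remark: left untethered, a 1,1-dimethoxy-3-silyloxybutadiene would bond through its nucleophilic CH2 carbon to the aryloxy-bearing β carbon of a propiolate and put OMe beside the ester (or expel the phenoxide); the ring A carboxyl is therefore used as a cleavable O–Si–O bridge to the diene, and the methyl ester is made afterwards (step 8).

Lettering: ring A = methyl benzoate ring (C1 CO2Me, C3 OH, C5 OMe, C6 O-aryl); ring B = methylsalicylate ring; ring C = methylpyrogallol ring; ring D = hydroxybenzenetricarboxylate ring.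

**Route**

Step 1
Reactants: 1 2,6-dihydroxy-4-methylbenzoic acid
Product: 2 tert-butyl 2,6-dihydroxy-4-methylbenzoate
Conditions: Me2NCH(OtBu)2, toluene, 80 °C
Reagents that add atoms: N,N-dimethylformamide di-tert-butyl acetal, CN(C)C(OC(C)(C)C)OC(C)(C)C
Why: Esterification with a formamide di-tert-butyl acetal alkylates only the carboxylate oxygen, so the tert-butyl ester forms without touching the two hydrogen-bonded phenols and without acid that could decarboxylate the substrate.

Step 2
Reactants: 2 tert-butyl 2,6-dihydroxy-4-methylbenzoate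
Product: 3 tert-butyl 2-(benzyloxy)-6-hydroxy-4-methylbenzoate
Conditions: BnBr (1.05 equiv), K2CO3, acetone, 56 °C
Reagents that add atoms: benzyl bromide, BrCc1ccccc1
Why: Williamson ether synthesis; with one equivalent of halide the symmetrical diol is alkylated once, because the remaining phenol stays locked in a hydrogen bond to the ester carbonyl.

Step 3
Reactants: 3 tert-butyl 2-(benzyloxy)-6-hydroxy-4-methylbenzoate
Product: 4 tert-butyl 2-(benzyloxy)-6-{[(E)-1,2-dichloroethenyl]oxy}-4-methylbenzoate
Conditions: Cl2C=CHCl, K2CO3, DMF, 70 °C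
Reagents that add atoms: trichloroethylene, ClC=C(Cl)Cl
Why: Base converts trichloroethylene into dichloroacetylene, and anti addition of the phenoxide across it (nucleophilic addition to a haloalkyne) gives the E dichlorovinyl aryl ether, the usual precursor of aryl alkynyl ethers.

Step 4
Reactants: 4 tert-butyl 2-(benzyloxy)-6-{[(E)-1,2-dichloroethenyl]oxy}-4-methylbenzoate
Product: 7 lithium 3-{3-(benzyloxy)-2-[(tert-butoxy)carbonyl]-5-methylphenoxy}prop-2-ynoate, via chloroethynyl ether 5 (not isolated), via lithium acetylide 6 (not isolated)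
Conditions: n-BuLi (2.1 equiv), THF, −78 °C; CO2, −78 °C to rt; evaporation, salt used crude
Reagents that add atoms: n-butyllithium, [Li]CCCC; carbon dioxide, O=C=O
Why: Dehydrochlorination and chlorine–lithium exchange give the lithium aryloxyacetylide, which is carboxylated by CO2 (acetylide carboxylation); the di-ortho-substituted tert-butyl ester is too hindered to be attacked at −78 °C.

Step 5
Reactants: 8 1,1-dimethoxyethene
Product: 9 4,4-dimethoxybut-3-en-2-one
Conditions: AcCl, pyridine, Et2O, 0 °C to rt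
Reagents that add atoms: acetyl chloride, CC(=O)Cl
Why: C-Acylation of the ketene acetal at its nucleophilic CH2 carbon by the acylpyridinium ion, followed by loss of HCl, gives the β,β-dimethoxy enone.

Step 6
Reactants: 9 4,4-dimethoxybut-3-en-2-one
Product: 11 chloro[(4,4-dimethoxybuta-1,3-dien-2-yl)oxy]di(propan-2-yl)silane, via lithium dienolate 10 (not isolated)
Conditions: LiN(iPr)2, THF, −78 °C; iPr2SiCl2 (3 equiv), −78 °C to rt; volatiles removed, used crude
Reagents that add atoms: dichlorodi(propan-2-yl)silane, CC(C)[Si](Cl)(Cl)C(C)C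
Why: Kinetic deprotonation of the methyl group (the only enolisable position) and O-silylation of the enolate by excess hindered dichlorosilane (silyl enol ether formation) leave one Si–Cl bond for the tether.

Step 7
Reactants: 7 lithium 3-{3-(benzyloxy)-2-[(tert-butoxy)carbonyl]-5-methylphenoxy}prop-2-ynoate; 11 chloro[(4,4-dimethoxybuta-1,3-dien-2-yl)oxy]di(propan-2-yl)silane
Product: 14 2-{3-(benzyloxy)-2-[(tert-butoxy)carbonyl]-5-methylphenoxy}-5-hydroxy-3-methoxybenzoic acid, via silyl ester 12 (not isolated), via bridged cycloadduct 13 (not isolated)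
Conditions: THF, 0 °C to rt; toluene (0.005 M), 150 °C, sealed tube; TsOH·H2O (cat.), MeOH, rt
Reagents that add atoms: none
Why: Proposed new method: O-silylation of carboxylate 7 by chlorosilane 11 gives silyl ester 12, whose diene (tether on the internal carbon C3) and ynoate then undergo a thermal intramolecular [4+2] cycloaddition to the bridged cyclohexa-1,4-diene 13; acidic methanol cleaves both Si–O bonds and the freed 3-oxo acetal loses methanol from C5 to give the phenol. The closest known reactions are the benzannulation of 1,1-dialkoxy-3-silyloxybutadienes with acetylenic esters and type 2 intramolecular Diels–Alder reactions run through disposable silicon tethers, which give 1,3-bridged adducts only when the tether is short. Ring A is closed by the cycloaddition itself, C1–C2 and C5–C6 forming together in a six-membered transition state while the O–Si–O–C(=O) bridge spans C1 and C3 as a transient seven-membered ring; no stereocentre remains after aromatisation. The selectivity needed is regiochemical, CH2 terminus to the carboxyl-bearing carbon C1 and acetal carbon to the aryloxy carbon C6, which runs against the polarity-matched pairing of the free partners; the four-atom bridge secures it because the opposite orientation would demand a 1,4-bridged ring that this bridge cannot span. High dilution suppresses the untethered, wrongly oriented addition, and the tert-butyl ester, benzyl ether and aryl alkynyl ether are spectators under neutral thermal conditions.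

Step 8
Reactants: 14 2-{3-(benzyloxy)-2-[(tert-butoxy)carbonyl]-5-methylphenoxy}-5-hydroxy-3-methoxybenzoic acid
Product: 15 tert-butyl 2-(benzyloxy)-6-[4-hydroxy-2-methoxy-6-(methoxycarbonyl)phenoxy]-4-methylbenzoate
Conditions: Me3SiCHN2, toluene/MeOH, 0 °C
Reagents that add atoms: (trimethylsilyl)diazomethane, C[Si](C)(C)C=[N+]=[N-]
Why: The carboxylic acid protonates the diazoalkane and the carboxylate is O-methylated (diazomethane-type esterification), much faster than the weakly acidic phenol.

Step 9
Reactants: 15 tert-butyl 2-(benzyloxy)-6-[4-hydroxy-2-methoxy-6-(methoxycarbonyl)phenoxy]-4-methylbenzoate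
Product: 16 tert-butyl 2-(benzyloxy)-6-[4-(benzyloxy)-2-methoxy-6-(methoxycarbonyl)phenoxy]-4-methylbenzoate
Conditions: BnBr, K2CO3, DMF, rt
Reagents that add atoms: benzyl bromide, BrCc1ccccc1
Why: Williamson ether synthesis on the only free phenol.

Step 10
Reactants: 16 tert-butyl 2-(benzyloxy)-6-[4-(benzyloxy)-2-methoxy-6-(methoxycarbonyl)phenoxy]-4-methylbenzoate
Product: 17 2-(benzyloxy)-6-[4-(benzyloxy)-2-methoxy-6-(methoxycarbonyl)phenoxy]-4-methylbenzoic acid
Conditions: TFA, CH2Cl2, 0 °C to rt
Reagents that add atoms: none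
Why: Acidolysis of the tert-butyl ester with loss of isobutene unmasks the ring B acid, while the methyl ester, the benzyl ethers and the diaryl ether are stable to brief TFA.

Step 11
Reactants: 18 5-methylbenzene-1,3-diol
Product: 19 1,3-bis(methoxymethoxy)-5-methylbenzene
Conditions: MOMCl, iPr2NEt, CH2Cl2, 0 °C to rt
Reagents that add atoms: chloromethyl methyl ether, COCCl
Why: O-Alkylation of both phenols by the chloromethyl ether (acetal protection) also installs the directing groups for step 12.

Step 12
Reactants: 19 1,3-bis(methoxymethoxy)-5-methylbenzene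
Product: 22 2,6-bis(methoxymethoxy)-4-methylphenol, via aryllithium 20 (not isolated), via dimethyl arylboronate 21 (not isolated)
Conditions: n-BuLi, THF, 0 °C; B(OMe)3, −78 °C to rt; H2O2, AcOH, 0 °C
Reagents that add atoms: hydrogen peroxide, OO
Why: Directed ortho-lithiation between the two MOM ethers, borylation and oxidative migration from boron to oxygen install the central phenol.

Step 13
Reactants: 23 benzene-1,2,3-tricarboxylic acid
Product: 24 2,6-bis(methoxycarbonyl)benzoic acid
Conditions: MeOH, H2SO4 (cat.), 65 °C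
Reagents that add atoms: methanol, CO
Why: Fischer esterification converts the two outer carboxyl groups, while the central one, flanked by two ortho substituents, does not reach the tetrahedral intermediate under these conditions.

Step 14
Reactants: 24 2,6-bis(methoxycarbonyl)benzoic acid; 22 2,6-bis(methoxymethoxy)-4-methylphenol
Product: 26 2-[2,6-bis(methoxymethoxy)-4-methylphenyl] 1,3-dimethyl benzene-1,2,3-tricarboxylate, via acid chloride 25 (not isolated)
Conditions: (COCl)2, DMF (cat.), CH2Cl2, rt; 22, Et3N, DMAP, CH2Cl2, 0 °C to rt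
Reagents that add atoms: none
Why: Acyl chloride formation and DMAP-catalysed O-acylation (nucleophilic acyl substitution) join ring D to the central oxygen of ring C.

Step 15
Reactants: 26 2-[2,6-bis(methoxymethoxy)-4-methylphenyl] 1,3-dimethyl benzene-1,2,3-tricarboxylate
Product: 28 2-[2,6-bis(methoxymethoxy)-4-methylphenyl] 1,3-dimethyl 5-hydroxybenzene-1,2,3-tricarboxylate, via pinacol boronate 27 (not isolated)
Conditions: [Ir(OMe)(cod)]2 (1.5 mol %), 4,4′-di-tert-butyl-2,2′-bipyridine, B2pin2, THF, 80 °C; Oxone (2KHSO5·KHSO4·K2SO4), acetone/H2O, rt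
Reagents that add atoms: potassium peroxymonosulfate, [K+].[O-]S(=O)(=O)OO
Why: Iridium-catalysed C–H borylation is sterically controlled and takes the only arene C–H with no ortho substituent (C5 of ring D, para to the aryl ester); peroxymonosulfate then oxidises the boronate to the phenol in the same flask.

Step 16
Reactants: 28 2-[2,6-bis(methoxymethoxy)-4-methylphenyl] 1,3-dimethyl 5-hydroxybenzene-1,2,3-tricarboxylate
Product: 29 2-[2,6-bis(methoxymethoxy)-4-methylphenyl] 1,3-dimethyl 5-(benzyloxy)benzene-1,2,3-tricarboxylate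
Conditions: BnBr, K2CO3, DMF, rt
Reagents that add atoms: benzyl bromide, BrCc1ccccc1
Why: Williamson ether synthesis on the only free phenol.

Step 17
Reactants: 29 2-[2,6-bis(methoxymethoxy)-4-methylphenyl] 1,3-dimethyl 5-(benzyloxy)benzene-1,2,3-tricarboxylate
Product: 30 2-(2,6-dihydroxy-4-methylphenyl) 1,3-dimethyl 5-(benzyloxy)benzene-1,2,3-tricarboxylate
Conditions: HCl, MeOH/THF, 40 °C
Reagents that add atoms: none
Why: Acid-catalysed acetal exchange with methanol removes both MOM groups; the hindered aryl ester, the methyl esters and the benzyl ether persist.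

Step 18
Reactants: 17 2-(benzyloxy)-6-[4-(benzyloxy)-2-methoxy-6-(methoxycarbonyl)phenoxy]-4-methylbenzoic acid; 30 2-(2,6-dihydroxy-4-methylphenyl) 1,3-dimethyl 5-(benzyloxy)benzene-1,2,3-tricarboxylate
Product: 32 tri-O-benzyl derivative of the target (benzyl ethers on the ring A C3 oxygen, the ring B phenol and the ring D phenol), via mixed anhydride 31 (not isolated)
Conditions: (CF3CO)2O, toluene, 0 °C to rt
Reagents that add atoms: none
Why: Mixed-anhydride esterification under acidic conditions (the classical depside coupling): the 2,6-dioxygenated aroyl trifluoroacetate acylates one phenol of the symmetrical diol, the un-ionised phenols cannot shift the ring D ester, and the second phenol, then flanked by two aryl esters, is not acylated.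

Step 19
Reactants: 32 tri-O-benzyl derivative of the target
Product: 33 target
Conditions: H2 (1 atm), Pd on carbon (10% Pd), EtOAc, rt
Reagents that add atoms: none
Why: Catalytic hydrogenolysis cleaves the three benzyl ethers under neutral conditions that leave the aryl esters, methyl esters and diaryl ether intact and give no opening for acyl migration.

**Compound list**

1 | 2,6-dihydroxy-4-methylbenzoic acid | Cc1cc(O)c(C(=O)O)c(O)c1 | starting material
2 | tert-butyl 2,6-dihydroxy-4-methylbenzoate | Cc1cc(O)c(C(=O)OC(C)(C)C)c(O)c1 | intermediate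
3 | tert-butyl 2-(benzyloxy)-6-hydroxy-4-methylbenzoate | Cc1cc(O)c(C(=O)OC(C)(C)C)c(OCc2ccccc2)c1 | intermediate
4 | tert-butyl 2-(benzyloxy)-6-{[(E)-1,2-dichloroethenyl]oxy}-4-methylbenzoate | Cl/C=C(/Cl)Oc1cc(C)cc(OCc2ccccc2)c1C(=O)OC(C)(C)C | intermediate
5 | tert-butyl 2-(benzyloxy)-6-[(chloroethynyl)oxy]-4-methylbenzoate | ClC#COc1cc(C)cc(OCc2ccccc2)c1C(=O)OC(C)(C)C | intermediate
6 | tert-butyl 2-(benzyloxy)-6-[(lithioethynyl)oxy]-4-methylbenzoate | [Li]C#COc1cc(C)cc(OCc2ccccc2)c1C(=O)OC(C)(C)C | intermediate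
7 | lithium 3-{3-(benzyloxy)-2-[(tert-butoxy)carbonyl]-5-methylphenoxy}prop-2-ynoate | [Li+].[O-]C(=O)C#COc1cc(C)cc(OCc2ccccc2)c1C(=O)OC(C)(C)C | intermediate
8 | 1,1-dimethoxyethene | C=C(OC)OC | starting material
9 | 4,4-dimethoxybut-3-en-2-one | CC(=O)C=C(OC)OC | intermediate
10 | lithium 4,4-dimethoxybuta-1,3-dien-2-olate | [Li+].[O-]C(=C)C=C(OC)OC | intermediate
11 | chloro[(4,4-dimethoxybuta-1,3-dien-2-yl)oxy]di(propan-2-yl)silane | COC(OC)=CC(=C)O[Si](Cl)(C(C)C)C(C)C | intermediate
12 | [(4,4-dimethoxybuta-1,3-dien-2-yl)oxy]di(propan-2-yl)silyl 3-{3-(benzyloxy)-2-[(tert-butoxy)carbonyl]-5-methylphenoxy}prop-2-ynoate | COC(OC)=CC(=C)O[Si](C(C)C)(C(C)C)OC(=O)C#COc1cc(C)cc(OCc2ccccc2)c1C(=O)OC(C)(C)C | intermediate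
13 | tert-butyl 2-(benzyloxy)-6-{[8,8-dimethoxy-5-oxo-3,3-di(propan-2-yl)-2,4-dioxa-3-silabicyclo[4.3.1]deca-1(9),6-dien-7-yl]oxy}-4-methylbenzoate (ring A as cyclohexa-1,4-diene, C1 carbonyl and C3 oxygen bridged by O–Si–O) | O=C1O[Si](C(C)C)(C(C)C)OC2=CC(OC)(OC)C(Oc3cc(C)cc(OCc4ccccc4)c3C(=O)OC(C)(C)C)=C1C2 | intermediate
14 | 2-{3-(benzyloxy)-2-[(tert-butoxy)carbonyl]-5-methylphenoxy}-5-hydroxy-3-methoxybenzoic acid | OC(=O)c1cc(O)cc(OC)c1Oc1cc(C)cc(OCc2ccccc2)c1C(=O)OC(C)(C)C | intermediate
15 | tert-butyl 2-(benzyloxy)-6-[4-hydroxy-2-methoxy-6-(methoxycarbonyl)phenoxy]-4-methylbenzoate | COC(=O)c1cc(O)cc(OC)c1Oc1cc(C)cc(OCc2ccccc2)c1C(=O)OC(C)(C)C | intermediate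
16 | tert-butyl 2-(benzyloxy)-6-[4-(benzyloxy)-2-methoxy-6-(methoxycarbonyl)phenoxy]-4-methylbenzoate | COC(=O)c1cc(OCc2ccccc2)cc(OC)c1Oc1cc(C)cc(OCc2ccccc2)c1C(=O)OC(C)(C)C | intermediate
17 | 2-(benzyloxy)-6-[4-(benzyloxy)-2-methoxy-6-(methoxycarbonyl)phenoxy]-4-methylbenzoic acid | COC(=O)c1cc(OCc2ccccc2)cc(OC)c1Oc1cc(C)cc(OCc2ccccc2)c1C(=O)O | intermediate
18 | 5-methylbenzene-1,3-diol | Cc1cc(O)cc(O)c1 | starting material
19 | 1,3-bis(methoxymethoxy)-5-methylbenzene | COCOc1cc(C)cc(OCOC)c1 | intermediate
20 | [2,6-bis(methoxymethoxy)-4-methylphenyl]lithium | [Li]c1c(OCOC)cc(C)cc1OCOC | intermediate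
21 | dimethyl [2,6-bis(methoxymethoxy)-4-methylphenyl]boronate | COB(OC)c1c(OCOC)cc(C)cc1OCOC | intermediate
22 | 2,6-bis(methoxymethoxy)-4-methylphenol | COCOc1cc(C)cc(OCOC)c1O | intermediate
23 | benzene-1,2,3-tricarboxylic acid | OC(=O)c1cccc(C(=O)O)c1C(=O)O | starting material
24 | 2,6-bis(methoxycarbonyl)benzoic acid | COC(=O)c1cccc(C(=O)OC)c1C(=O)O | intermediate
25 | dimethyl 2-(chlorocarbonyl)benzene-1,3-dicarboxylate | COC(=O)c1cccc(C(=O)OC)c1C(=O)Cl | intermediate
26 | 2-[2,6-bis(methoxymethoxy)-4-methylphenyl] 1,3-dimethyl benzene-1,2,3-tricarboxylate | COC(=O)c1cccc(C(=O)OC)c1C(=O)Oc1c(OCOC)cc(C)cc1OCOC | intermediate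
27 | 2-[2,6-bis(methoxymethoxy)-4-methylphenyl] 1,3-dimethyl 5-(4,4,5,5-tetramethyl-1,3,2-dioxaborolan-2-yl)benzene-1,2,3-tricarboxylate | COC(=O)c1cc(B2OC(C)(C)C(C)(C)O2)cc(C(=O)OC)c1C(=O)Oc1c(OCOC)cc(C)cc1OCOC | intermediate
28 | 2-[2,6-bis(methoxymethoxy)-4-methylphenyl] 1,3-dimethyl 5-hydroxybenzene-1,2,3-tricarboxylate | COC(=O)c1cc(O)cc(C(=O)OC)c1C(=O)Oc1c(OCOC)cc(C)cc1OCOC | intermediate
29 | 2-[2,6-bis(methoxymethoxy)-4-methylphenyl] 1,3-dimethyl 5-(benzyloxy)benzene-1,2,3-tricarboxylate | COC(=O)c1cc(OCc2ccccc2)cc(C(=O)OC)c1C(=O)Oc1c(OCOC)cc(C)cc1OCOC | intermediate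
30 | 2-(2,6-dihydroxy-4-methylphenyl) 1,3-dimethyl 5-(benzyloxy)benzene-1,2,3-tricarboxylate | COC(=O)c1cc(OCc2ccccc2)cc(C(=O)OC)c1C(=O)Oc1c(O)cc(C)cc1O | intermediate
31 | 2-(benzyloxy)-6-[4-(benzyloxy)-2-methoxy-6-(methoxycarbonyl)phenoxy]-4-methylbenzoic trifluoroacetic anhydride | COC(=O)c1cc(OCc2ccccc2)cc(OC)c1Oc1cc(C)cc(OCc2ccccc2)c1C(=O)OC(=O)C(F)(F)F | intermediate
32 | tri-O-benzyl derivative of the target (benzyl on ring A C3–O, ring B phenol O, ring D phenol O) | COC(=O)c1cc(OCc2ccccc2)cc(OC)c1Oc1cc(C)cc(OCc2ccccc2)c1C(=O)Oc1cc(C)cc(O)c1OC(=O)c1c(C(=O)OC)cc(OCc2ccccc2)cc1C(=O)OC | intermediate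
33 | target | COC(=O)c1cc(O)cc(OC)c1Oc1cc(C)cc(O)c1C(=O)Oc1cc(C)cc(O)c1OC(=O)c1c(C(=O)OC)cc(O)cc1C(=O)OC | target

**Step count and risks**

Total steps: 19. Longest linear sequence: 10 steps (1, 2, 3, 4, 7, 8, 9, 10, 18, 19).

Steps most likely to fail:

1. Step 7 (Proposed new method). The tethered cycloaddition may not take place at all: the bridge forces a contra-polar orientation through a strained bridgehead-diene transition state, and prolonged heating can then lead to desilylation, breakdown of the ketene acetal or untethered addition in the wrong orientation. The fallback is a copper-mediated Ullmann diaryl ether synthesis and sets out from phenol 3. Methyl 3-hydroxy-5-methoxybenzoate F1 is iodinated para to its hydroxyl group (NIS, MeCN, 0 °C) to methyl 5-hydroxy-2-iodo-3-methoxybenzoate F2. This is benzylated (BnBr, K2CO3, DMF) to methyl 5-(benzyloxy)-2-iodo-3-methoxybenzoate F3. F3 is then coupled with 3 (CuI, picolinic acid, K3PO4, DMSO, 90 °C), the ortho ester of the iodide assisting the substitution. The product is 16, where the route is rejoined before step 10.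

2. Step 18. The second phenol may be acylated as well, the ring D acyl group may migrate to a neighbouring oxygen, or two hindered partners may fail to couple. The fallback differentiates the two phenols by protection and sets out from 29. One MOM group is removed (HCl, MeOH, stopped at partial conversion, diol and unchanged 29 recycled) to give 2-[2-hydroxy-6-(methoxymethoxy)-4-methylphenyl] 1,3-dimethyl 5-(benzyloxy)benzene-1,2,3-tricarboxylate F6. Acid 17 is converted with (COCl)2 and catalytic DMF into 2-(benzyloxy)-6-[4-(benzyloxy)-2-methoxy-6-(methoxycarbonyl)phenoxy]-4-methylbenzoyl chloride F7. F6 is acylated by F7 (pyridine, DMAP, CH2Cl2) to the MOM ether of the tri-O-benzyl derivative of the target, F8. HCl in MeOH removes the last MOM group and returns the route at 32.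

3. Step 4. n-BuLi may attack the benzylic ether or the ester instead of the dichlorovinyl group, or the alkynoate salt may decompose while the solvent is removed. The fallback forms the aryloxy–alkyne bond by addition–elimination and sets out from phenol 3. Its potassium phenoxide (K2CO3, DMF, 0 °C) displaces bromide from prop-2-en-1-yl 3-bromoprop-2-ynoate F4, giving tert-butyl 2-(benzyloxy)-4-methyl-6-{[3-oxo-3-(prop-2-en-1-yloxy)prop-1-yn-1-yl]oxy}benzoate F5. Palladium-catalysed allyl transfer to lithium 2-ethylhexanoate (Pd(PPh3)4, THF, rt) then precipitates lithium salt 7, where the route is rejoined.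

**Further compounds**

F1 | step 7 | methyl 3-hydroxy-5-methoxybenzoate | COC(=O)c1cc(O)cc(OC)c1
F2 | step 7 | methyl 5-hydroxy-2-iodo-3-methoxybenzoate | COC(=O)c1cc(O)cc(OC)c1I
F3 | step 7 | methyl 5-(benzyloxy)-2-iodo-3-methoxybenzoate | COC(=O)c1cc(OCc2ccccc2)cc(OC)c1I
F4 | step 4 | prop-2-en-1-yl 3-bromoprop-2-ynoate | C=CCOC(=O)C#CBr
F5 | step 4 | tert-butyl 2-(benzyloxy)-4-methyl-6-{[3-oxo-3-(prop-2-en-1-yloxy)prop-1-yn-1-yl]oxy}benzoate | C=CCOC(=O)C#COc1cc(C)cc(OCc2ccccc2)c1C(=O)OC(C)(C)C
F6 | step 18 | 2-[2-hydroxy-6-(methoxymethoxy)-4-methylphenyl] 1,3-dimethyl 5-(benzyloxy)benzene-1,2,3-tricarboxylate | COC(=O)c1cc(OCc2ccccc2)cc(C(=O)OC)c1C(=O)Oc1c(O)cc(C)cc1OCOC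
F7 | step 18 | 2-(benzyloxy)-6-[4-(benzyloxy)-2-methoxy-6-(methoxycarbonyl)phenoxy]-4-methylbenzoyl chloride | COC(=O)c1cc(OCc2ccccc2)cc(OC)c1Oc1cc(C)cc(OCc2ccccc2)c1C(=O)Cl
F8 | step 18 | methoxymethyl ether of the tri-O-benzyl derivative of the target (MOM on the free ring C phenol) | COC(=O)c1cc(OCc2ccccc2)cc(OC)c1Oc1cc(C)cc(OCc2ccccc2)c1C(=O)Oc1cc(C)cc(OCOC)c1OC(=O)c1c(C(=O)OC)cc(OCc2ccccc2)cc1C(=O)OC
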